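The readings come from a simulation on assumed constants; scatter was added.

The autumn run, charged with 0.12 M of substrate, had turned 40.9% of it into product by 12.0 min, while the noon run, charged with 0.29 M, had turned 25.9%, each figure being the mean of the product reading and the substrate missing, and I built my reckoning for elm and ash on that fall.

common to all: partner 0.198 M; free catalyst 2.6 mM; added ligand 4.6 mM

|  | substrate | remark | time |
|---|---|---|---|
| autumn | 0.12 M | run made earlier |  |
| winter | 0.17 M | run made earlier |  |
| noon | 0.29 M | run made earlier |  |
| elm | 0.11 M |  | 12 min |
| ash | 0.30 M |  | 12 min |

- autumn (time / min: product / %, substrate / %): 1.50: 6.4, 91.2; 4.00: 17.0, 81.5; 8.00: 30.4, 69.4; 12.0: 40.5, 58.8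
- winter (time / min: product / %, substrate / %): 1.50: 4.2, 93.5; 4.00: 17.3, 85.2; 8.00: 24.9, 73.5; 12.0: 36.4, 63.4
- noon (time / min: product / %, substrate / %): 1.50: 5.6, 94.2; 4.00: 9.2, 89.6; 8.00: 19.8, 80.7; 12.0: 25.0, 73.2

(standard deviation of a reading: 1 percentage point)



1. which of the two ends with the higher amount of product, in percent of the substrate charged ("neither" if they lie within 2 percentage points) (elm / ash / neither)
2. product at the end, in percent of the substrate charged, elm
3. product at the end, in percent of the substrate charged, ash

I started my scale from the pseudo-first-order case: with partner, catalyst, added ligand and time fixed, a step first order in substrate gives the same percent at any charge, so elm and ash would both stand at the autumn 40.9%. The readings refuse this, since autumn and noon differ by 15 percentage points against a scatter of 1 point.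

I therefore added a second process, a limit on output, writing product concentration as C[substrate]/(K+[substrate]), which makes the percent C/(K+[substrate]) and its inverse a straight line in the charge. Autumn and noon then give the ceiling C, the product concentration that this line approaches at large charge when read at 12 min, 0.120 M, and K = 0.175 M. That moved elm to 42.3% and ash down to 25.4%. The winter run, left out of the line, came out at 34.9% against 36.5% read, so I held my figures to about that miss.

The third addition was the slowing within a run: autumn made 6.4% in its first 1.50 min but 10 points in its last 4.00 min, a lower yield per minute. I made no separate correction for it, since I had taken C and K from runs read at the asked time with the same partner, catalyst and added ligand as elm and ash.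

The forecast also chose elm, with 42% and 25.5%, on the ground that “Percent conversion therefore falls as the charge rises”.

The simulation gives 42.2% for elm and 25.4% for ash, so elm ends higher. At 12.0 min, catalyst intermediate A holds 60.1% of the catalyst charged in ash and 26.2% in elm, while the product of ash stands at 63.3% of the ceiling and that of elm at 38.6%.

    substrate + free catalyst → catalyst intermediate A (k = 73.5 M⁻¹ min⁻¹)
    partner + catalyst intermediate A → catalyst intermediate B (k = 24.2 M⁻¹ min⁻¹)
    catalyst intermediate B → free catalyst + product (k = 740 min⁻¹)
    free catalyst → spent catalyst (k = 0.118 min⁻¹)
    free catalyst + added ligand ⇌ idle complex, settled at all times (K = 220 M⁻¹)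

For the flask like ash but with 0.75 M of substrate, the same ceiling and K give 13.0%, and the computed result is 12.3%.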